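Ring A is traced back to a seven-membered homologue: the C3–C4 bond is disconnected so that C18 sits inside an A-homo ring as one carbon of a C4–C18 epoxide. The route exploits the fact that C4 of ring A carries the methyl C19, the one-carbon oxygenated arm C18 and the two ring bonds to C3 and C5. In a single operation a Lewis-acid epoxide rearrangement contracts the ring, creates quaternary C4 with defined configuration and extrudes C18 as the aldehyde. The substrate is a trans-fused cyclohexanone/1-methylcycloheptene oxide (C9 ketone, C20 methyl on C10) whose epoxide oxygen lies anti to C20.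

Key step: step 5

Remark: labdane locants (C1–C20) are used for all bicyclic compounds and labdane names give constitution only (configuration as stated and as in the SMILES); 5-iodopent-1-ene is taken as a purchasable reagent (one Finkelstein exchange from 5-bromopent-1-ene), and the chiral copper ligand is used as the enantiomer that gives the 3R adduct.

Step 1
Reactants: 1 2-methylcyclohex-2-en-1-one
Product: 3 trimethyl{[(3R)-2-methyl-3-(prop-1-en-2-yl)cyclohex-1-en-1-yl]oxy}silane, via bromomagnesium enolate 2 (not isolated)
Conditions: CH2=C(CH3)MgBr (1.3 equiv), Cu(OTf)2 (4 mol %), chiral imidazolinium chloride (NHC precursor, 5 mol %), Et2O, −30 °C; then Me3SiCl, Et3N, HMPA, −30 °C → rt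
Reagents that add atoms: isopropenylmagnesium bromide, C=C(C)[Mg]Br; chlorotrimethylsilane, C[Si](C)(C)Cl
Why: Copper-catalysed enantioselective conjugate addition of a Grignard reagent to an α-substituted cyclic enone, in which the chiral carbene–copper complex should select the enone face and so set C5 (3R), while O-silylation of the magnesium enolate locks the tetrasubstituted enolate regiochemistry needed for step 2.

Step 2
Reactants: 3 trimethyl{[(3R)-2-methyl-3-(prop-1-en-2-yl)cyclohex-1-en-1-yl]oxy}silane; 4 5-iodopent-1-ene
Product: 6 (2R,3R)-2-methyl-2-(pent-4-en-1-yl)-3-(prop-1-en-2-yl)cyclohexan-1-one, via lithium enolate 5 (not isolated)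
Conditions: MeLi (1.05 equiv), THF, 0 °C; then HMPA, 4 (1.5 equiv), −78 °C → rt
Reagents that add atoms: none
Why: Regiospecific generation of the lithium enolate from the silyl enol ether followed by SN2 enolate alkylation, in which the iodide should enter C10 anti to the pseudoaxial isopropenyl group on C5 and so set the quaternary centre with the pentenyl chain trans to the isopropenyl group.

Step 3
Reactants: 6 (2R,3R)-2-methyl-2-(pent-4-en-1-yl)-3-(prop-1-en-2-yl)cyclohexan-1-one
Product: 7 (4aR,9aR)-5,9a-dimethyl-2,3,4,4a,7,8,9,9a-octahydro-1H-benzo[7]annulen-1-one (trans-fused A-homo enone; C4=C18 alkene)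
Conditions: second-generation Grubbs catalyst (5 mol %), CH2Cl2 (0.01 M), 40 °C
Reagents that add atoms: none
Why: Ring-closing metathesis between the terminal and the 1,1-disubstituted alkene should close the trans-fused cycloheptene with loss of ethene, helped by the quaternary centre and tolerated by the ketone.

Step 4
Reactants: 7 (4aR,9aR)-5,9a-dimethyl-2,3,4,4a,7,8,9,9a-octahydro-1H-benzo[7]annulen-1-one
Product: 8 A-homo epoxy ketone (C4–C18 epoxide of 7; oxygen on the face of H5 and anti to the C20 methyl)
Conditions: mCPBA (1.1 equiv), NaHCO3, CH2Cl2, 0 °C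
Reagents that add atoms: 3-chloroperoxybenzoic acid, OOC(=O)c1cccc(Cl)c1
Why: Prilezhaev epoxidation of the only alkene, in which the peracid should approach from the face of H5, away from the axial C20 methyl on C10, while the cold buffered medium should keep the acid-labile epoxide intact and Baeyer–Villiger oxidation of the hindered ketone slow.

Step 5
Reactants: 8 A-homo epoxy ketone
Product: 9 (1S,4aR,8aR)-1,4a-dimethyl-5-oxodecahydronaphthalene-1-carbaldehyde (trans-decalin; C9 ketone; C19 methyl axial; C18 formyl equatorial)
Conditions: MeAl(OAr)2 (MABR; Ar = 4-bromo-2,6-di-tert-butylphenyl; 2.2 equiv, from Me3Al and ArOH), CH2Cl2, −78 → −20 °C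
Reagents that add atoms: none
Why: The bulky, oxophilic aluminium Lewis acid binds the epoxide oxygen and ionises the C4–O bond at the tertiary carbon, and the ring bond C18–C3 shifts to C4 on the face opposite the departing oxygen while the aluminium alkoxide collapses to the C18 formyl group. The closest known reaction type is the Meinwald rearrangement of 1-methylcycloalkene oxides to ring-contracted 1-methylcycloalkanecarbaldehydes. Ring A is closed not by cyclisation of a chain but by a 1,2-alkyl shift that contracts the seven-membered ring to the six-membered one. The new quaternary centre C4 is formed with inversion, so the epoxide face fixed in step 4 decides its configuration: the formyl group ends up on the former oxygen face (equatorial, trans to C20) and the methyl C19 axial. The selectivity needed is migration of C3 over hydride from C18; it should be secured by the steric demand of the aryloxide ligands on aluminium and by the flexible seven-membered ring, which lets the C18–C3 bond align with the developing vacancy at C4. The hindered C9 ketone stays a spectator, and the excess of reagent allows for any Lewis acid that it binds.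

Step 6
Reactants: 9 (1S,4aR,8aR)-1,4a-dimethyl-5-oxodecahydronaphthalene-1-carbaldehyde
Product: 10 (4aR,5S,8aR)-5-(hydroxymethyl)-5,8a-dimethyl-3,4,4a,5,6,7,8,8a-octahydronaphthalen-1(2H)-one
Conditions: NaBH4 (0.4 equiv), EtOH/CH2Cl2, −78 → −40 °C
Reagents that add atoms: none
Why: Chemoselective borohydride reduction, in which the aldehyde should be reduced far faster at low temperature than the C9 ketone flanked by quaternary C10.

Step 7
Reactants: 10 (4aR,5S,8aR)-5-(hydroxymethyl)-5,8a-dimethyl-3,4,4a,5,6,7,8,8a-octahydronaphthalen-1(2H)-one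
Product: 11 (4aR,5S,8aR)-5-[(benzyloxy)methyl]-5,8a-dimethyl-3,4,4a,5,6,7,8,8a-octahydronaphthalen-1(2H)-one
Conditions: benzyl 2,2,2-trichloroacetimidate (1.5 equiv), TfOH (5 mol %), CH2Cl2/cyclohexane, 0 °C → rt
Reagents that add atoms: benzyl 2,2,2-trichloroacetimidate, N=C(OCc1ccccc1)C(Cl)(Cl)Cl
Why: Acid-catalysed O-benzylation with the trichloroacetimidate protects the neopentyl C18 alcohol without base, so the enolisable ketone is left alone.

Step 8
Reactants: 11 (4aR,5S,8aR)-5-[(benzyloxy)methyl]-5,8a-dimethyl-3,4,4a,5,6,7,8,8a-octahydronaphthalen-1(2H)-one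
Product: 13 C8=C9 enol triflate of 11 (18-benzyloxy bicyclic alken-9-yl trifluoromethanesulfonate), via potassium enolate 12 (not isolated)
Conditions: KN(SiMe3)2 (1.2 equiv), THF, −78 °C; then PhNTf2 (1.3 equiv), −78 → 0 °C
Reagents that add atoms: N-phenylbis(trifluoromethanesulfonimide), FC(F)(F)S(=O)(=O)N(c1ccccc1)S(=O)(=O)C(F)(F)F
Why: Enolate O-sulfonylation, in which deprotonation can only occur at C8 because C10 is quaternary, so the enol triflate should form as a single regioisomer.

Step 9
Reactants: 14 methyl hydrogen (R)-3-methylglutarate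
Product: 15 methyl (3R)-5-hydroxy-3-methylpentanoate
Conditions: BH3·THF (1.1 equiv), THF, −10 °C → rt; MeOH quench
Reagents that add atoms: none
Why: Chemoselective borane reduction of the free carboxylic acid in the presence of the methyl ester differentiates the two arms (acid carbon becomes C15) without touching the stereocentre.

Step 10
Reactants: 15 methyl (3R)-5-hydroxy-3-methylpentanoate
Product: 16 methyl (3R)-5-[(tert-butyldimethylsilyl)oxy]-3-methylpentanoate
Conditions: tBuMe2SiCl, imidazole, DMF, 0 °C → rt
Reagents that add atoms: tert-butyldimethylsilyl chloride, CC(C)(C)[Si](C)(C)Cl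
Why: Standard silylation of a primary alcohol, which blocks lactonisation and gives a C15 protecting group orthogonal to the C18 benzyl ether.

Step 11
Reactants: 16 methyl (3R)-5-[(tert-butyldimethylsilyl)oxy]-3-methylpentanoate
Product: 17 (3S)-5-[(tert-butyldimethylsilyl)oxy]-3-methylpentan-1-ol
Conditions: LiAlH4, THF, 0 °C
Reagents that add atoms: none
Why: Hydride reduction of the ester to the primary alcohol (the future C11), with the silyl ether stable to LiAlH4 at 0 °C.

Step 12
Reactants: 17 (3S)-5-[(tert-butyldimethylsilyl)oxy]-3-methylpentan-1-ol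
Product: 18 tert-butyl{[(3R)-5-iodo-3-methylpentyl]oxy}dimethylsilane
Conditions: PPh3, I2, imidazole, CH2Cl2, 0 °C → rt
Reagents that add atoms: iodine, [I][I]
Why: Appel-type iodination, in which iodide displaces the oxyphosphonium group at the primary carbon by SN2 under neutral conditions that spare the silyl ether.

Step 13
Reactants: 18 tert-butyl{[(3R)-5-iodo-3-methylpentyl]oxy}dimethylsilane; 13 C8=C9 enol triflate of 11
Product: 20 18-benzyloxy-15-(tert-butyldimethylsilyloxy)-17-norlabd-8-ene (13S; ring stereocentres as in 11), via alkylzinc iodide 19 (not isolated)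
Conditions: Zn dust, LiCl, THF, 40 °C; then 13, Pd(dppf)Cl2 (5 mol %), THF/NMP, 60 °C
Reagents that add atoms: none
Why: Negishi cross-coupling, in which the primary alkylzinc iodide from zinc insertion should couple with the enol triflate under palladium catalysis with a wide-bite-angle diphosphine that disfavours β-hydride elimination, placing the side chain on C9 and the alkene regiospecifically at C8–C9.

Step 14
Reactants: 20 18-benzyloxy-15-(tert-butyldimethylsilyloxy)-17-norlabd-8-ene
Product: 22 18-benzyloxy-15-(tert-butyldimethylsilyloxy)-17-norlabdan-8-ol (8-OH equatorial and trans to C20; H9 trans to C20), via C8 alkylborane 21 (not isolated)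
Conditions: BH3·THF (3 equiv), THF, 0 °C → rt; then NaOH, H2O2, H2O, 0 °C → rt
Reagents that add atoms: hydrogen peroxide, OO
Why: Hydroboration–oxidation, in which boron adds to the less substituted C8 and hydrogen to C9 in a syn fashion on the face anti to the axial C20 methyl, which sets H9 trans to C20 (side chain equatorial) and gives the equatorial C8 alcohol.

Step 15
Reactants: 22 18-benzyloxy-15-(tert-butyldimethylsilyloxy)-17-norlabdan-8-ol
Product: 23 18-benzyloxy-15-(tert-butyldimethylsilyloxy)-17-norlabdan-8-one
Conditions: Dess–Martin periodinane, CH2Cl2, rt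
Reagents that add atoms: none
Why: Dess–Martin oxidation of the secondary alcohol gives the C8 ketone under mild conditions, and C9 cannot be eroded by enolisation because its side chain is already in the favoured equatorial position.

Step 16
Reactants: 23 18-benzyloxy-15-(tert-butyldimethylsilyloxy)-17-norlabdan-8-one
Product: 24 18-benzyloxy-15-(tert-butyldimethylsilyloxy)labd-8(17)-ene
Conditions: Ph3PCH3Br, KOtBu, toluene, 80 °C
Reagents that add atoms: methyltriphenylphosphonium bromide, C[P+](c1ccccc1)(c1ccccc1)c1ccccc1.[Br-]
Why: Wittig methylenation with the non-stabilised ylide converts the hindered ketone into the exocyclic C8=C17 alkene and brings in C17.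

Step 17
Reactants: 24 18-benzyloxy-15-(tert-butyldimethylsilyloxy)labd-8(17)-ene
Product: 25 18-benzyloxy-15-(tert-butyldimethylsilyloxy)-8,17-epoxylabdane (epoxide oxygen trans to C20)
Conditions: mCPBA, NaHCO3, CH2Cl2, 0 °C
Reagents that add atoms: 3-chloroperoxybenzoic acid, OOC(=O)c1cccc(Cl)c1
Why: Prilezhaev epoxidation, in which the peracid should attack the exocyclic alkene from the equatorial direction, away from the syn-axial C20 methyl, so that the oxygen on C8 is trans to C20.

Step 18
Reactants: 25 18-benzyloxy-15-(tert-butyldimethylsilyloxy)-8,17-epoxylabdane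
Product: 26 18-benzyloxy-15-(tert-butyldimethylsilyloxy)labdan-8-ol (8-OH trans to C20; C17 methyl axial)
Conditions: LiAlH4, THF, 0 °C → rt
Reagents that add atoms: none
Why: Hydride opening of the epoxide by SN2 attack at the primary C17 leaves the C8–O bond untouched, so the tertiary alcohol keeps its oxygen trans to C20 and the new C17 methyl is axial.

Step 19
Reactants: 26 18-benzyloxy-15-(tert-butyldimethylsilyloxy)labdan-8-ol
Product: 27 18-benzyloxylabdane-8,15-diol
Conditions: Bu4NF, THF, rt
Reagents that add atoms: none
Why: Fluoride-induced desilylation frees the primary C15 alcohol while the benzyl ether and the tertiary alcohol are untouched.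

Step 20
Reactants: 27 18-benzyloxylabdane-8,15-diol; 28 Meldrum's acid
Product: 29 18-benzyloxy-8-hydroxylabdan-15-yl hydrogen malonate
Conditions: 28 (1.2 equiv), toluene, 90 °C
Reagents that add atoms: none
Why: Thermal ring opening of Meldrum's acid by an alcohol (acylation with loss of acetone) gives the malonic half ester, and the unhindered primary C15 alcohol should react far faster than the hindered tertiary C8 alcohol at a temperature below that of decarboxylation.

Step 21
Reactants: 29 18-benzyloxy-8-hydroxylabdan-15-yl hydrogen malonate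
Product: 30 3-({(3S)-5-[(1S,2S,4aS,5S,8aR)-2-hydroxy-5-(hydroxymethyl)-2,5,8a-trimethyldecahydronaphthalen-1-yl]-3-methylpentyl}oxy)-3-oxopropanoic acid (target)
Conditions: H2 (1 atm), Pd/C (10 %), EtOAc, rt
Reagents that add atoms: none
Why: Catalytic hydrogenolysis of the benzyl ether is neutral, so the malonic half ester and the tertiary alcohol survive, and no alkene remains to be reduced.

Compound list
1 | 2-methylcyclohex-2-en-1-one | CC1=CCCCC1=O | starting material
2 | bromomagnesium (3R)-2-methyl-3-(prop-1-en-2-yl)cyclohex-1-en-1-olate (formed in the flask) | C=C(C)[C@H]1CCCC(O[Mg]Br)=C1C | intermediate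
3 | trimethyl{[(3R)-2-methyl-3-(prop-1-en-2-yl)cyclohex-1-en-1-yl]oxy}silane | C=C(C)[C@H]1CCCC(O[Si](C)(C)C)=C1C | intermediate
4 | 5-iodopent-1-ene | C=CCCCI | starting material
5 | lithium (3R)-2-methyl-3-(prop-1-en-2-yl)cyclohex-1-en-1-olate (formed in the flask) | C=C(C)[C@H]1CCCC(O[Li])=C1C | intermediate
6 | (2R,3R)-2-methyl-2-(pent-4-en-1-yl)-3-(prop-1-en-2-yl)cyclohexan-1-one (pentenyl trans to isopropenyl) | O=C1[C@](C)(CCCC=C)[C@@H](C(C)=C)CCC1 | intermediate
7 | (4aR,9aR)-5,9a-dimethyl-2,3,4,4a,7,8,9,9a-octahydro-1H-benzo[7]annulen-1-one (trans-fused A-homo enone, C4=C18 alkene) | O=C1[C@]2(C)CCCC=C(C)[C@H]2CCC1 | intermediate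
8 | A-homo epoxy ketone (trans-fused; C4–C18 epoxide with oxygen on the face of H5, anti to the C20 methyl; C9 ketone) | O=C1[C@]2(C)CCC[C@@H]3O[C@]3(C)[C@H]2CCC1 | intermediate
9 | (1S,4aR,8aR)-1,4a-dimethyl-5-oxodecahydronaphthalene-1-carbaldehyde (trans-decalin, C9 ketone, C19 methyl axial and cis to C20, C18 formyl equatorial) | O=C1[C@]2(C)CCC[C@](C)(C=O)[C@H]2CCC1 | intermediate
10 | (4aR,5S,8aR)-5-(hydroxymethyl)-5,8a-dimethyl-3,4,4a,5,6,7,8,8a-octahydronaphthalen-1(2H)-one | O=C1[C@]2(C)CCC[C@](C)(CO)[C@H]2CCC1 | intermediate
11 | (4aR,5S,8aR)-5-[(benzyloxy)methyl]-5,8a-dimethyl-3,4,4a,5,6,7,8,8a-octahydronaphthalen-1(2H)-one | O=C1[C@]2(C)CCC[C@](C)(COCc3ccccc3)[C@H]2CCC1 | intermediate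
12 | potassium C8=C9 enolate of 11 (formed in the flask) | [K]OC1=CCC[C@@H]2[C@@](C)(COCc3ccccc3)CCC[C@@]12C | intermediate
13 | C8=C9 enol triflate of 11 (18-benzyloxy; ring stereocentres as in 11) | O=S(=O)(OC1=CCC[C@@H]2[C@@](C)(COCc3ccccc3)CCC[C@@]12C)C(F)(F)F | intermediate
14 | methyl hydrogen (R)-3-methylglutarate | C[C@H](CC(=O)O)CC(=O)OC | starting material
15 | methyl (3R)-5-hydroxy-3-methylpentanoate | C[C@H](CCO)CC(=O)OC | intermediate
16 | methyl (3R)-5-[(tert-butyldimethylsilyl)oxy]-3-methylpentanoate | C[C@H](CCO[Si](C)(C)C(C)(C)C)CC(=O)OC | intermediate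
17 | (3S)-5-[(tert-butyldimethylsilyl)oxy]-3-methylpentan-1-ol | C[C@H](CCO[Si](C)(C)C(C)(C)C)CCO | intermediate
18 | tert-butyl{[(3R)-5-iodo-3-methylpentyl]oxy}dimethylsilane | C[C@H](CCO[Si](C)(C)C(C)(C)C)CCI | intermediate
19 | {(3R)-5-[(tert-butyldimethylsilyl)oxy]-3-methylpentyl}zinc iodide (formed in the flask) | C[C@H](CCO[Si](C)(C)C(C)(C)C)CC[Zn]I | intermediate
20 | 18-benzyloxy-15-(tert-butyldimethylsilyloxy)-17-norlabd-8-ene (13S; C4, C5, C10 as in 11) | C[C@H](CCO[Si](C)(C)C(C)(C)C)CCC1=CCC[C@@H]2[C@@](C)(COCc3ccccc3)CCC[C@@]12C | intermediate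
21 | C8 alkylborane from 20 (boron on C8 and H on C9, both trans to C20; formed in the flask) | C[C@H](CCO[Si](C)(C)C(C)(C)C)CC[C@H]1[C@]2(C)CCC[C@](C)(COCc3ccccc3)[C@H]2CC[C@@H]1B | intermediate
22 | 18-benzyloxy-15-(tert-butyldimethylsilyloxy)-17-norlabdan-8-ol (8-OH equatorial, trans to C20; H9 trans to C20; side chain equatorial) | C[C@H](CCO[Si](C)(C)C(C)(C)C)CC[C@H]1[C@]2(C)CCC[C@](C)(COCc3ccccc3)[C@H]2CC[C@@H]1O | intermediate
23 | 18-benzyloxy-15-(tert-butyldimethylsilyloxy)-17-norlabdan-8-one | C[C@H](CCO[Si](C)(C)C(C)(C)C)CC[C@H]1[C@]2(C)CCC[C@](C)(COCc3ccccc3)[C@H]2CCC1=O | intermediate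
24 | 18-benzyloxy-15-(tert-butyldimethylsilyloxy)labd-8(17)-ene | C[C@H](CCO[Si](C)(C)C(C)(C)C)CC[C@H]1[C@]2(C)CCC[C@](C)(COCc3ccccc3)[C@H]2CCC1=C | intermediate
25 | 18-benzyloxy-15-(tert-butyldimethylsilyloxy)-8,17-epoxylabdane (epoxide oxygen trans to C20) | C[C@H](CCO[Si](C)(C)C(C)(C)C)CC[C@H]1[C@]2(C)CCC[C@](C)(COCc3ccccc3)[C@H]2CC[C@@]14CO4 | intermediate
26 | 18-benzyloxy-15-(tert-butyldimethylsilyloxy)labdan-8-ol (8-OH trans to C20, C17 methyl axial) | C[C@H](CCO[Si](C)(C)C(C)(C)C)CC[C@H]1[C@]2(C)CCC[C@](C)(COCc3ccccc3)[C@H]2CC[C@]1(C)O | intermediate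
27 | 18-benzyloxylabdane-8,15-diol | C[C@H](CCO)CC[C@H]1[C@]2(C)CCC[C@](C)(COCc3ccccc3)[C@H]2CC[C@]1(C)O | intermediate
28 | Meldrum's acid (2,2-dimethyl-1,3-dioxane-4,6-dione) | CC1(C)OC(=O)CC(=O)O1 | starting material
29 | 18-benzyloxy-8-hydroxylabdan-15-yl hydrogen malonate | C[C@H](CCOC(=O)CC(=O)O)CC[C@H]1[C@]2(C)CCC[C@](C)(COCc3ccccc3)[C@H]2CC[C@]1(C)O | intermediate
30 | 3-({(3S)-5-[(1S,2S,4aS,5S,8aR)-2-hydroxy-5-(hydroxymethyl)-2,5,8a-trimethyldecahydronaphthalen-1-yl]-3-methylpentyl}oxy)-3-oxopropanoic acid | C[C@H](CCOC(=O)CC(=O)O)CC[C@H]1[C@]2(C)CCC[C@](C)(CO)[C@H]2CC[C@]1(C)O | target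

Total step count: 21. Longest linear sequence: 17 steps (steps 1–8, then 13–21); the side chain 18 takes 4 steps (9–12).

Steps most likely to fail

Step 5. What may go wrong: hydride from C18 migrates in place of C3 and gives the seven-membered ring ketone, or a free C4 cation erodes the stereospecificity. The fallback sets out from 7 and comes back at 9, and lets the geometry of a halohydrin decide what migrates. Alkene 7 is treated with NBS in aqueous acetone (bromonium ion on the face anti to C20, water at tertiary C4 from the C20 face) to give the bromohydrin F1. K2CO3 in MeOH closes it to the diastereomeric epoxy ketone F2, with oxygen syn to C20. MgBr2·OEt2 in Et2O/toluene opens F2 at C4 with inversion to the bromomagnesium bromohydrinate F3, which is not isolated. On warming, the ring bond C18–C3 is antiperiplanar to the C4–Br bond when that bond is pseudo-equatorial, whereas the C18 hydrogen is not, so the ring bond should shift to C4 with a second inversion (halohydrin semipinacol ring contraction). Two inversions from the syn epoxide lead to the same aldehyde 9.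

Step 1. What may go wrong: insufficient facial discrimination by the chiral copper catalyst with an alkenyl Grignard reagent, so that material of low enantiomeric purity is carried forward. The fallback sets out from 10 and comes back at 10 as a classical resolution. Alcohol 10 of insufficient purity (or racemic 10 from a ligand-free CuBr·SMe2-catalysed run of step 1) is acylated with (1S)-camphanic chloride (pyridine, DMAP, CH2Cl2). The diastereomeric esters are separated by crystallisation or chromatography, and the camphanate F4 of the wanted enantiomer is cleaved by methanolysis (K2CO3, MeOH) to return enantiopure 10.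

Step 4. What may go wrong: the peracid attacks the C20 face of the flexible seven-membered ring, or shows low facial selectivity. The fallback sets out from 7 and comes back at 8, and inverts the face that receives oxygen. NBS in aqueous acetone puts bromine on C18 on the face that electrophiles prefer (in this case the C20 face) and water on tertiary C4 from the opposite face, giving the bromohydrin F5. K2CO3 in MeOH then closes the C4 alkoxide onto C18 with inversion, which gives 8 with oxygen anti to C20.

Further compounds
F1 | step 5 | bromohydrin of 7 (C18–Br anti to C20, C4–OH syn to C20) | O=C1[C@]2(C)CCC[C@H](Br)[C@@](C)(O)[C@H]2CCC1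
F2 | step 5 | diastereomeric A-homo epoxy ketone (oxygen syn to C20) | O=C1[C@]2(C)CCC[C@H]3O[C@@]3(C)[C@H]2CCC1
F3 | step 5 | bromomagnesium bromohydrinate (C4–Br anti to C20, C18–OMgBr syn to C20) | O=C1[C@]2(C)CCC[C@@H](O[Mg]Br)[C@](C)(Br)[C@H]2CCC1
F4 | step 1 | (1S)-camphanate of 10 | O=C1[C@]2(C)CCC[C@](C)(COC(=O)[C@@]34CC[C@@](C)(C(=O)O3)C4(C)C)[C@H]2CCC1
F5 | step 4 | bromohydrin of 7 (C18–Br syn to C20, C4–OH anti to C20) | O=C1[C@]2(C)CCC[C@@H](Br)[C@](C)(O)[C@H]2CCC1
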